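The vessel was closed, stirred and isothermal, and I booked substrate as the limiting reagent, with the gas phase held at 100 mM.

| setting | eta | theta | flask |
|---|---|---|---|
| substrate | 0.50 M | 0.50 M | 0.50 M |
| gas phase | 100 mM (held) | 100 mM (held) | 100 mM (held) |
| free catalyst | 0.70 mM | 1.1 mM | 0.50 mM |
| remark | run made earlier | run made earlier |  |
| time |  |  | 2.5 h |

- eta (time / min: target / %): 8.00: 4; 25.0: 9; 40.0: 11; 60.0: 19; 90.0: 25
- theta (time / min: target / %): 8.00: 2; 15.0: 7; 25.0: 11; 50.0: 22; 90.0: 32

(each reading ± 1.5 percentage points)

- at the start none of the gas phase is in solution

- west: doubling the amount of free catalyst, all else as stated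
- north: doubling the transfer coefficient of the gas phase, all else as stated
- east: doubling the saturation concentration of gas phase, all else as stated

1. target at 2.5 h, in percent of the substrate charged
2. the change that raises the amount of target at 2.5 h, in percent of the substrate charged most ("none" if none brings more than 2 percentage points) (west / north / east / none)
3. amount of target at 2.5 h, in percent of the substrate charged, after north

The ledger opened with 0.50 M of substrate, and the readings gave one entry, target. Theta's reading of 22% at 50.0 min lay between eta's 19% and 25% once theta's clock was stretched to 78.6 min, so I took the rate as first order in [free catalyst]. I therefore used eta-time, the clock time multiplied by [free catalyst] and divided by eta's [free catalyst]: 107 min for the flask. That lies between eta's last reading at 90.0 min and theta's last at 141 min, and interpolating gave me 27.3% target. That entry is 0.137 M, more than the 100 mM that saturation holds, so, if each target takes one gas, that entry needed the gas phase to keep crossing over. The remaining 72.7% stayed unassigned, as substrate or as anything the runs did not read.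

The forecast gave 27%, chose west and put north at 28%, reading the reaction as “roughly first order in catalyst”.

The flask gave 23.0%, below my entry at eta-time 107 min, and 24.0% after north; without north its books closed with 61.2% substrate, 23.0% target and 15.8% side product, counted at two substrates each.

    gas phase ⇌ dissolved gas, rate k1*(csat - [dissolved gas]) (kL = 4.20 h⁻¹)
    substrate + dissolved gas + free catalyst ⇌ free catalyst + target (K = 11.0 M⁻¹, k = 9600 M⁻² h⁻¹)
    substrate + target → side product (k = 0.550 M⁻¹ h⁻¹)
    dissolved gas + free catalyst → spent catalyst (k = 7.30 M⁻¹ h⁻¹)

The choice of west would fall if a run showed east gaining more than west; here west gained 8.6 percentage points and east 6.4 points. A flask at 0.50 mM read at 90.0 min has eta-time 64.3 min, just past eta's 19% at 60.0 min, and it held 20.3%.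

The earlier runs and the new flask are calculated with constants of no real substance; scatter was added.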